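**Plan**

- Numbering (eremophilane): ring A = C1–C5 and C10, ring B = C5–C10, C14 on C5, C15 on C4, C11 (with C12, C13) on C7. Ring B holds two skipped alkenes, C6=C7 and C9=C10, on either side of oxygen-bearing C8 and hinged on quaternary C5. This 1,4-cyclohexadiene is the imprint of an alkyne (C6≡C7) added across a diene C5=C10–C9=C8 that carries oxygen on C8.
- Retrosynthesis: the C11 hydroperoxide goes back to an isopropenyl and then an acetyl group, the C8 ketone to a C8 ethyl ether, O-1 to C1–H. C5–C6 and C7–C8 are then cut together, giving but-3-yn-2-one and a ring A (E)-1-ethoxydiene, and C9–C10 is cut last (enol triflate plus (E)-2-ethoxyvinylboronate).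
- Forward: ring A is a bought cyclohexenone that is oxygenated at C3 and C10; the two-carbon enol ether is coupled on; ring B closes in one cycloaddition; C1, C11 and C8 are then adjusted and two silyl groups removed.
- Stereochemistry: C3 from CBS reduction; C4 from hydride addition anti to the C3 silyloxy group; C5 from cycloaddition anti to the pseudoaxial C15; C1 from SeO2 ene hydroxylation through the axial hydrogen; the Z ester geometry comes with angelic acid.

Key step: step 8

Assumption: the target is read as (1R,3S,4R,5R) in the numbering above, with O-1, O-3, C14 and C15 all on one face, called β here.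

Step 1
Reactants: 1 2,3-dimethylcyclohex-2-en-1-one
Product: 2 (S)-2,3-dimethylcyclohex-2-en-1-ol
Conditions: (R)-2-methyl-CBS-oxazaborolidine (10 mol %), BH3·SMe2, THF, −20 °C; MeOH quench
Reagents that add atoms: none
Why: Corey–Bakshi–Shibata reduction, in which the 2-methyl-substituted alkene arm acts as the large group, so that the (R)-oxazaborolidine is expected to give the (S)-carbinol, the future C3.

Step 2
Reactants: 2 (S)-2,3-dimethylcyclohex-2-en-1-ol
Product: 3 (S)-tert-butyl[(2,3-dimethylcyclohex-2-en-1-yl)oxy]dimethylsilane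
Conditions: TBSCl, imidazole, DMF, rt
Reagents that add atoms: tert-butyldimethylsilyl chloride, CC(C)(C)[Si](C)(C)Cl
Why: Routine silyl ether formation on a secondary allylic alcohol, giving a group that survives the oxidation, hydride and methyllithium chemistry of steps 3 and 4 and shields one ring face.

Step 3
Reactants: 3 (S)-tert-butyl[(2,3-dimethylcyclohex-2-en-1-yl)oxy]dimethylsilane
Product: 4 (S)-4-(tert-butyldimethylsilyloxy)-2,3-dimethylcyclohex-2-en-1-one
Conditions: CrO3, 3,5-dimethylpyrazole, CH2Cl2, −20 °C
Reagents that add atoms: chromium trioxide, O=[Cr](=O)=O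
Why: Allylic C–H oxidation with the CrO3–3,5-dimethylpyrazole complex should take the ring CH2 next to the tetrasubstituted alkene, because A(1,2) strain holds the silyloxy group pseudoaxial so that the carbinol C–H lies near the alkene plane and is not activated, while methyl groups are the least reactive allylic sites.

Step 4
Reactants: 4 (S)-4-(tert-butyldimethylsilyloxy)-2,3-dimethylcyclohex-2-en-1-one
Product: 7 (3R,4S)-4-(tert-butyldimethylsilyloxy)-2,3-dimethylcyclohex-1-en-1-yl trifluoromethanesulfonate, via dimethylphenylsilyl enol ether 5 (not isolated), via lithium enolate 6 (not isolated)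
Conditions: [(Ph3P)CuH]6 (cat.), PhMe2SiH, toluene, rt; MeLi, THF, 0 °C; N-(5-chloropyridin-2-yl)bis(trifluoromethanesulfonimide), −78 °C → rt
Reagents that add atoms: N-(5-chloropyridin-2-yl)bis(trifluoromethanesulfonimide), O=S(=O)(N(c1ccc(Cl)cn1)S(=O)(=O)C(F)(F)F)C(F)(F)F; in the intermediates only: dimethylphenylsilane, C[SiH](C)c1ccccc1 (silicon of 5); methyllithium, [Li]C (lithium of 6)
Why: Copper hydride 1,4-hydrosilylation (conjugate reduction) puts hydride on C4 anti to the pseudoaxial C3 silyloxy group, leaving C15 cis to O-3, and the regiodefined enol silane is unmasked by MeLi and O-triflated, so the C5=C10 position of the enol triflate is fixed by construction.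

Step 5
Reactants: 7 (3R,4S)-4-(tert-butyldimethylsilyloxy)-2,3-dimethylcyclohex-1-en-1-yl trifluoromethanesulfonate
Product: 8 (3R,4S)-4-hydroxy-2,3-dimethylcyclohex-1-en-1-yl trifluoromethanesulfonate
Conditions: HF·pyridine, MeCN, 0 °C → rt
Reagents that add atoms: none
Why: Acidic fluoride desilylation, which enol triflates tolerate, whereas basic fluoride could attack the sulfonate.

Step 6
Reactants: 9 angelic acid, (Z)-2-methylbut-2-enoic acid; 8 (3R,4S)-4-hydroxy-2,3-dimethylcyclohex-1-en-1-yl trifluoromethanesulfonate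
Product: 11 (1S,2R)-2,3-dimethyl-4-(trifluoromethylsulfonyloxy)cyclohex-3-en-1-yl (Z)-2-methylbut-2-enoate, via angelic 2,4,6-trichlorobenzoic anhydride 10 (not isolated)
Conditions: 2,4,6-trichlorobenzoyl chloride, Et3N, toluene, rt; then 8, 80 °C (no DMAP)
Reagents that add atoms: none
Why: Yamaguchi-type mixed-anhydride esterification without DMAP is the established way to angeloylate a hindered secondary alcohol without Z to E isomerisation, and the robust enol triflate tolerates the heating.

Step 7
Reactants: 11 (1S,2R)-2,3-dimethyl-4-(trifluoromethylsulfonyloxy)cyclohex-3-en-1-yl (Z)-2-methylbut-2-enoate; 12 2-[(E)-2-ethoxyethenyl]-4,4,5,5-tetramethyl-1,3,2-dioxaborolane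
Product: 13 (1S,2R)-4-[(E)-2-ethoxyethenyl]-2,3-dimethylcyclohex-3-en-1-yl (Z)-2-methylbut-2-enoate
Conditions: Pd(PPh3)4 (5 mol %), K3PO4, 1,4-dioxane/H2O (10:1), 70 °C
Reagents that add atoms: none
Why: Suzuki–Miyaura coupling of an enol triflate with an alkenylboronate retains alkene geometry, so the E enol ether that the cycloaddition needs comes with the reagent, and the homoallylic ester cannot ionise to a π-allyl complex.

Step 8
Reactants: 13 (1S,2R)-4-[(E)-2-ethoxyethenyl]-2,3-dimethylcyclohex-3-en-1-yl (Z)-2-methylbut-2-enoate; 14 but-3-yn-2-one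
Product: 15 3β-angeloyloxy-8α-ethoxy-13-noreremophila-6,9-dien-11-one (7-acetyl cycloadduct; 3S,4R,5R,8S)
Conditions: 14 (4 equiv), 2,6-di-tert-butyl-4-methylphenol (cat.), toluene, 90 °C, sealed tube
Reagents that add atoms: none
Why: A concerted, asynchronous normal-demand [4+2] cycloaddition joins the electron-rich (E)-1-ethoxydiene to the ynone; the C8 ethoxy group makes C5 the nucleophilic terminus, so C5 bonds to the unsubstituted alkyne carbon C6 and C8 to the acyl-bearing C7, which is the usual ortho orientation of 1-alkoxydienes and also pairs the hindered terminus with the smallest possible partner. The closest known reactions are cycloadditions of 1-alkoxy- and 1-silyloxy-1,3-dienes with ynones, and of 2-methyl-1-vinylcyclohexenes with acetylenic esters, which build an angular methyl-bearing quaternary carbon in the same way. Ring B closes as a six-membered ring by this intermolecular cycloaddition, both new bonds (C5–C6 and C7–C8) forming in the one step, and it emerges as a 1,4-diene that cannot aromatise because C5 is quaternary. The C5 stereocentre is set by C15: A(1,2) strain with C14 holds C15 pseudoaxial on C4, so the ynone approaches C5 from the opposite face and C14 ends cis to C15 and O-3, while C8 follows from suprafacial addition to the E enol ether (ethoxy trans to C14) and is erased in step 12. The step needs regio- and facial selectivity, secured by the C8 ethoxy group and the C4 methyl group respectively, and the radical inhibitor and a temperature below that of the 1,5-hydrogen shift of the cis-methyl diene guard against the known side reactions.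

Step 9
Reactants: 15 3β-angeloyloxy-8α-ethoxy-13-noreremophila-6,9-dien-11-one
Product: 16 3β-angeloyloxy-8α-ethoxy-1β-hydroxy-13-noreremophila-6,9-dien-11-one (1R)
Conditions: SeO2 (0.5 equiv), t-BuOOH, CH2Cl2, rt
Reagents that add atoms: selenium dioxide (oxygen carrier), O=[Se]=O; tert-butyl hydroperoxide (terminal oxidant), CC(C)(C)OO
Why: SeO2 allylic hydroxylation (ene reaction, then [2,3]-sigmatropic shift) should occur at C1 because C9=C10 is the only electron-rich alkene and selenium adds to its less substituted end C9 on the β face (the α face is covered by the C8 ethoxy group), only the axial 1β-hydrogen is aligned with the π bond, and the sigmatropic shift returns oxygen to that same face, as in the 4β-hydroxylation of Δ5-steroids beside an angular methyl group.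

Step 10
Reactants: 16 3β-angeloyloxy-8α-ethoxy-1β-hydroxy-13-noreremophila-6,9-dien-11-one
Product: 17 3β-angeloyloxy-8α-ethoxy-1β-(triethylsilyloxy)-13-noreremophila-6,9-dien-11-one
Conditions: TESOTf, 2,6-lutidine, CH2Cl2, −78 → 0 °C
Reagents that add atoms: triethylsilyl trifluoromethanesulfonate, CC[Si](CC)(CC)OS(=O)(=O)C(F)(F)F
Why: Silylation of the hindered axial allylic alcohol with a silyl triflate gives a group that protects O-1 from DDQ and leaves together with the silyl peroxide in the last step.

Step 11
Reactants: 17 3β-angeloyloxy-8α-ethoxy-1β-(triethylsilyloxy)-13-noreremophila-6,9-dien-11-one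
Product: 18 3β-angeloyloxy-8α-ethoxy-1β-(triethylsilyloxy)eremophila-6,9,11-triene
Conditions: Ph3PCH3Br, KN(SiMe3)2 (slight deficit), THF, 0 °C → rt
Reagents that add atoms: methyltriphenylphosphonium bromide, C[P+](c1ccccc1)(c1ccccc1)c1ccccc1.[Br-]
Why: Wittig methylenation of the only ketone present, with the ylide made from a slight deficit of base so that the angelate is neither attacked nor isomerised, at a stage where C1 is not yet γ to a ketone and cannot epimerise.

Step 12
Reactants: 18 3β-angeloyloxy-8α-ethoxy-1β-(triethylsilyloxy)eremophila-6,9,11-triene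
Product: 19 3β-angeloyloxy-1β-(triethylsilyloxy)eremophila-6,9,11-trien-8-one
Conditions: DDQ, CH2Cl2/pH 7 phosphate buffer, 0 °C
Reagents that add atoms: water, O
Why: Oxidative cleavage of an allylic ether by DDQ, in which hydride abstraction from the bis-allylic, oxygen-bearing C8–H gives an ethoxy-stabilised cation that water converts through the hemiketal into the ketone, a hydride transfer expected to outrun any cycloaddition of DDQ to the diene, with quaternary C5 ruling out aromatisation.

Step 13
Reactants: 19 3β-angeloyloxy-1β-(triethylsilyloxy)eremophila-6,9,11-trien-8-one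
Product: 20 3β-angeloyloxy-1β-(triethylsilyloxy)-11-(triethylsilylperoxy)eremophila-6,9-dien-8-one
Conditions: Co(acac)2 (cat.), O2 (1 atm), Et3SiH, 1,2-dichloroethane, rt
Reagents that add atoms: dioxygen, O=O; triethylsilane, CC[SiH](CC)CC
Why: Mukaiyama–Isayama hydrosilylperoxidation, in which a cobalt hydride transfers a hydrogen atom to the terminal CH2, the tertiary C11 radical captures O2 (the other allylic terminus C6 is neopentylic and attack there would take the alkene out of the ring enone) and the peroxyl group is silylated, with no stereocentre formed.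

Step 14
Reactants: 20 3β-angeloyloxy-1β-(triethylsilyloxy)-11-(triethylsilylperoxy)eremophila-6,9-dien-8-one
Product: 21 3β-angeloyloxy-1β-hydroxy-11-hydroperoxyeremophila-6,9-dien-8-one (CNP0300636.1; 1R,3S,4R,5R)
Conditions: HF·pyridine, pyridine/THF, 0 °C
Reagents that add atoms: none
Why: Fluoride cleavage of both Si–O bonds under mildly acidic conditions should free the C1 hydroxyl and the hydroperoxide without touching the angelate, the dienone or the O–O bond.

**Compound list**

1 | 2,3-dimethylcyclohex-2-en-1-one | CC1=C(C)C(=O)CCC1 | starting material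
2 | (S)-2,3-dimethylcyclohex-2-en-1-ol | O[C@H]1CCCC(C)=C1C | intermediate
3 | (S)-tert-butyl[(2,3-dimethylcyclohex-2-en-1-yl)oxy]dimethylsilane | CC(C)(C)[Si](C)(C)O[C@H]1CCCC(C)=C1C | intermediate
4 | (S)-4-(tert-butyldimethylsilyloxy)-2,3-dimethylcyclohex-2-en-1-one | CC(C)(C)[Si](C)(C)O[C@H]1CCC(=O)C(C)=C1C | intermediate
5 | dimethylphenylsilyl enol ether of (2R,3R,4S)-4-(tert-butyldimethylsilyloxy)-2,3-dimethylcyclohexanone (C5=C10 enol silane, C4 methyl cis to O-3) | CC(C)(C)[Si](C)(C)O[C@H]1CCC(O[Si](C)(C)c2ccccc2)=C(C)[C@H]1C | intermediate (not isolated)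
6 | lithium enolate corresponding to 5 | CC(C)(C)[Si](C)(C)O[C@H]1CCC(O[Li])=C(C)[C@H]1C | intermediate (not isolated)
7 | (3R,4S)-4-(tert-butyldimethylsilyloxy)-2,3-dimethylcyclohex-1-en-1-yl trifluoromethanesulfonate | CC(C)(C)[Si](C)(C)O[C@H]1CCC(OS(=O)(=O)C(F)(F)F)=C(C)[C@H]1C | intermediate
8 | (3R,4S)-4-hydroxy-2,3-dimethylcyclohex-1-en-1-yl trifluoromethanesulfonate | O[C@H]1CCC(OS(=O)(=O)C(F)(F)F)=C(C)[C@H]1C | intermediate
9 | angelic acid, (Z)-2-methylbut-2-enoic acid | C/C=C(/C)C(=O)O | starting material
10 | angelic 2,4,6-trichlorobenzoic anhydride | C/C=C(/C)C(=O)OC(=O)c1c(Cl)cc(Cl)cc1Cl | intermediate (not isolated)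
11 | (1S,2R)-2,3-dimethyl-4-(trifluoromethylsulfonyloxy)cyclohex-3-en-1-yl (Z)-2-methylbut-2-enoate | C/C=C(/C)C(=O)O[C@H]1CCC(OS(=O)(=O)C(F)(F)F)=C(C)[C@H]1C | intermediate
12 | 2-[(E)-2-ethoxyethenyl]-4,4,5,5-tetramethyl-1,3,2-dioxaborolane | CCO/C=C/B1OC(C)(C)C(C)(C)O1 | starting material
13 | (1S,2R)-4-[(E)-2-ethoxyethenyl]-2,3-dimethylcyclohex-3-en-1-yl (Z)-2-methylbut-2-enoate (ring A diene C5=C10–C9=C8–OEt, C3 angelate and C4 methyl cis) | C/C=C(/C)C(=O)O[C@H]1CCC(/C=C/OCC)=C(C)[C@H]1C | intermediate
14 | but-3-yn-2-one | C#CC(C)=O | starting material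
15 | 3β-angeloyloxy-8α-ethoxy-13-noreremophila-6,9-dien-11-one (7-acetyl cycloadduct; 3S,4R,5R,8S; C14, C15 and O-3 β, ethoxy α) | C/C=C(/C)C(=O)O[C@H]1CCC2=C[C@H](OCC)C(C(C)=O)=C[C@]2(C)[C@H]1C | intermediate
16 | 3β-angeloyloxy-8α-ethoxy-1β-hydroxy-13-noreremophila-6,9-dien-11-one (1R,3S,4R,5R,8S) | C/C=C(/C)C(=O)O[C@H]1C[C@@H](O)C2=C[C@H](OCC)C(C(C)=O)=C[C@]2(C)[C@H]1C | intermediate
17 | 3β-angeloyloxy-8α-ethoxy-1β-(triethylsilyloxy)-13-noreremophila-6,9-dien-11-one | C/C=C(/C)C(=O)O[C@H]1C[C@@H](O[Si](CC)(CC)CC)C2=C[C@H](OCC)C(C(C)=O)=C[C@]2(C)[C@H]1C | intermediate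
18 | 3β-angeloyloxy-8α-ethoxy-1β-(triethylsilyloxy)eremophila-6,9,11-triene (7-isopropenyl) | C/C=C(/C)C(=O)O[C@H]1C[C@@H](O[Si](CC)(CC)CC)C2=C[C@H](OCC)C(C(C)=C)=C[C@]2(C)[C@H]1C | intermediate
19 | 3β-angeloyloxy-1β-(triethylsilyloxy)eremophila-6,9,11-trien-8-one | C/C=C(/C)C(=O)O[C@H]1C[C@@H](O[Si](CC)(CC)CC)C2=CC(=O)C(C(C)=C)=C[C@]2(C)[C@H]1C | intermediate
20 | 3β-angeloyloxy-1β-(triethylsilyloxy)-11-(triethylsilylperoxy)eremophila-6,9-dien-8-one | C/C=C(/C)C(=O)O[C@H]1C[C@@H](O[Si](CC)(CC)CC)C2=CC(=O)C(C(C)(C)OO[Si](CC)(CC)CC)=C[C@]2(C)[C@H]1C | intermediate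
21 | 3β-angeloyloxy-1β-hydroxy-11-hydroperoxyeremophila-6,9-dien-8-one (1R,3S,4R,5R) | C/C=C(/C)C(=O)O[C@H]1C[C@@H](O)C2=CC(=O)C(C(C)(C)OO)=C[C@]2(C)[C@H]1C | target

**Step count and risks**

Total: 14 steps. Longest linear sequence: 14 steps (1 → 21); compounds 9, 12 and 14 are bought.

Steps most likely to fail:

1. Step 8. The cycloaddition at the fully substituted diene terminus may be too slow, so that polymerisation of the ynone and the 1,5-hydrogen shift of the diene take over. Fallback: setting out from 13, the ketone is replaced as dienophile by the smaller and more electrophilic aldehyde propynal (toluene, 40 °C), which should add with the same regio- and facial sense to give the 7-formyl cycloadduct F1. Addition of MeMgBr (THF, −78 °C; the aldehyde reacts far faster than the hindered angelate) would give the C11 carbinol F2 as an epimer mixture. Dess–Martin oxidation then comes back to the route at 15.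

2. Step 9. Oxygen may be delivered to the α face of C1 (ring A reacting through a twist form), or the carbinol may be over-oxidised, so that the 1-epimer or mixtures result. Fallback: setting out from 15, the allylic oxidation product is taken on as the 1α-carbinol F3 and methylenated as in step 11 with excess ylide to the isopropenyl carbinol F4. Dess–Martin oxidation gives the 1-ketone F5, then the only ketone in the molecule. Luche reduction (NaBH4, CeCl3·7H2O, MeOH, −78 °C) follows, in which hydride can approach C1 only from the α face, away from the syn-axial C14 methyl and C3 ester, to give the axial 1β-alcohol F6. Silylation with TESOTf and 2,6-lutidine comes back to the route at 18. The stereocentre is then set by ketone reduction instead of by the ene step.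

3. Step 13. The allylic radical formed by hydrogen-atom transfer may capture oxygen at C6 instead of C11, or the dienone may be reduced. Fallback: setting out from 19, conjugate reduction with [(Ph3P)CuH]6 (hydride to C6, the only unsubstituted β-carbon), followed by equilibration with Et3N, should give the 7(11),9-dien-8-one F7. A Schenck ene reaction with singlet oxygen (O2, tetraphenylporphyrin, visible light, CH2Cl2, −20 °C) then follows the rule for s-cis enones: hydrogen is taken from the alkyl group on the α-carbon (C6) and oxygen goes to the β-carbon (C11). This gives the 1-O-silylated 11-hydroperoxide F8 with the C6=C7 alkene restored. HF·pyridine removes the C1 silyl group and comes back to the route at 21.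

**Further compounds**

F1 | step 8 | 3β-angeloyloxy-8α-ethoxy-12,13-dinoreremophila-6,9-dien-11-al (7-formyl cycloadduct) | C/C=C(/C)C(=O)O[C@H]1CCC2=C[C@H](OCC)C(C=O)=C[C@]2(C)[C@H]1C
F2 | step 8 | 3β-angeloyloxy-8α-ethoxy-13-noreremophila-6,9-dien-11-ol (C11 epimers) | C/C=C(/C)C(=O)O[C@H]1CCC2=C[C@H](OCC)C(C(C)O)=C[C@]2(C)[C@H]1C
F3 | step 9 | 3β-angeloyloxy-8α-ethoxy-1α-hydroxy-13-noreremophila-6,9-dien-11-one (1-epimer of 16) | C/C=C(/C)C(=O)O[C@H]1C[C@H](O)C2=C[C@H](OCC)C(C(C)=O)=C[C@]2(C)[C@H]1C
F4 | step 9 | 3β-angeloyloxy-8α-ethoxyeremophila-6,9,11-trien-1α-ol | C/C=C(/C)C(=O)O[C@H]1C[C@H](O)C2=C[C@H](OCC)C(C(C)=C)=C[C@]2(C)[C@H]1C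
F5 | step 9 | 3β-angeloyloxy-8α-ethoxyeremophila-6,9,11-trien-1-one | C/C=C(/C)C(=O)O[C@H]1CC(=O)C2=C[C@H](OCC)C(C(C)=C)=C[C@]2(C)[C@H]1C
F6 | step 9 | 3β-angeloyloxy-8α-ethoxyeremophila-6,9,11-trien-1β-ol | C/C=C(/C)C(=O)O[C@H]1C[C@@H](O)C2=C[C@H](OCC)C(C(C)=C)=C[C@]2(C)[C@H]1C
F7 | step 13 | 3β-angeloyloxy-1β-(triethylsilyloxy)eremophila-7(11),9-dien-8-one | C/C=C(/C)C(=O)O[C@H]1C[C@@H](O[Si](CC)(CC)CC)C2=CC(=O)C(=C(C)C)C[C@]2(C)[C@H]1C
F8 | step 13 | 3β-angeloyloxy-11-hydroperoxy-1β-(triethylsilyloxy)eremophila-6,9-dien-8-one | C/C=C(/C)C(=O)O[C@H]1C[C@@H](O[Si](CC)(CC)CC)C2=CC(=O)C(C(C)(C)OO)=C[C@]2(C)[C@H]1C
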